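**Plan**

- Retrosynthesis: the target flavone is cut first at the O–acyl bond of a pivalate that masks the C3' hydroxyl, then at O1–C8a of ring C, and last at C2–C3 of the resulting 1,3-diketone.
- Forward: the ring B acid is pivaloylated and converted to its chloride, joined to 3,4,5-trimethoxyacetophenone by C-acylation (C2–C3), and ring C is then closed by anodic dehydrogenative C–H/O–H coupling of the diketone enol onto ring A (O1–C8a). Methanolysis frees the phenol.
- Enabling feature: ring A is a 3,4,5-trimethoxybenzoyl unit whose two ortho C–H carbons (either one becomes C8a) are equivalent, so C–O closure within ring A can only give the 6,7,8-trimethoxy pattern.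
- Stereochemistry: the target is achiral; no stereocentre has to be set.

Key step: step 4

Remark: flavone numbering (O1, C2, C3, C4, C4a, C5–C8, C8a; ring B positions primed) is used throughout, also for the open-chain precursors.

**Route**

Step 1
Reactants: 1 3-hydroxy-4,5-dimethoxybenzoic acid
Product: 2 3,4-dimethoxy-5-(pivaloyloxy)benzoic acid
Conditions: NaOH (2.1 equiv), H2O/THF, 0 °C; pivaloyl chloride (1.15 equiv), 0 °C to rt; then aq. HCl to pH 2
Reagents that add atoms: pivaloyl chloride CC(C)(C)C(Cl)=O
Why: Schotten–Baumann O-acylation, in which the phenoxide of the dianion is far more nucleophilic than the carboxylate and any mixed anhydride formed at the carboxylate is hydrolysed back in the aqueous medium, so only the aryl pivalate should persist.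

Step 2
Reactants: 2 3,4-dimethoxy-5-(pivaloyloxy)benzoic acid
Product: 3 3,4-dimethoxy-5-(pivaloyloxy)benzoyl chloride
Conditions: (COCl)2 (1.5 equiv), DMF (cat.), CH2Cl2, 0 °C to rt; evaporate and use crude
Reagents that add atoms: oxalyl chloride O=C(Cl)C(=O)Cl
Why: DMF-catalysed (Vilsmeier-type) conversion of a carboxylic acid into its chloride, conditions to which the aryl pivalate and the methyl ethers are inert.

Step 3
Reactants: 3 3,4-dimethoxy-5-(pivaloyloxy)benzoyl chloride; 4 1-(3,4,5-trimethoxyphenyl)ethanone (3,4,5-trimethoxyacetophenone)
Product: 5 2,3-dimethoxy-5-[3-oxo-3-(3,4,5-trimethoxyphenyl)propanoyl]phenyl pivalate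
Conditions: MgBr2·OEt2 (2.5 equiv), i-Pr2NEt (3 equiv), CH2Cl2, rt; 1 M aq. HCl work-up
Reagents that add atoms: none
Why: Claisen-type C-acylation under soft enolisation, in which magnesium coordination lets the amine base enolise the methyl ketone, the enolate is acylated at carbon, and the product rests as an unreactive magnesium diketonate, so a second acylation is blocked and the pivalate never meets a strong base.

Step 4
Reactants: 5 2,3-dimethoxy-5-[3-oxo-3-(3,4,5-trimethoxyphenyl)propanoyl]phenyl pivalate
Product: 6 2,3-dimethoxy-5-(6,7,8-trimethoxy-4-oxo-4H-chromen-2-yl)phenyl pivalate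
Conditions: undivided cell, graphite anode, platinum cathode, Bu4NBF4 (0.1 M), dry 1,1,1,3,3,3-hexafluoropropan-2-ol, constant current (ca. 2 mA cm−2, about 2.2 F per mole), rt
Reagents that add atoms: none
Why: Proposed new method: anodic one-electron oxidation of the Z-enol of 5 in hexafluoroisopropanol should give a radical cation centred on the trimethoxyphenyl ring A, whose ortho carbon (ortho to one methoxyl, para to another) is attacked by the enol oxygen on C2, and a second electron transfer with loss of two protons restores the arene while hydrogen is evolved at the cathode. The closest known reaction types are the anodic dehydrogenative C–H/O–H lactonisation of biaryl-2-carboxylic acids to benzocoumarins and the FeCl3-mediated oxidative C–O cyclisation of electron-rich aryl ketone enols to benzofurans; a 1,3-diketone enol oxygen has not been used in this way to form a 4-pyranone. Ring C closes as a six-membered ring by attack of oxygen on the sp2 carbon C8a (6-endo-trig when the C4a–C8a bond is counted), and this is the only cyclisation open to the oxidised diketone, since attack through C3 would give a four-membered ring. No stereocentre is formed. The step needs closure onto ring A and not ring B: ring A carries three methoxyl donors and two equivalent ortho C–H bonds, whereas in ring B the pivaloyloxy group lowers the electron density, shields C2' and leaves C6' without a para methoxyl donor. The vinylogous ester 6 should be harder to oxidise than the enolised diketone 5, so limiting the charge to slightly above two electrons per molecule should guard against over-oxidation.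

Step 5
Reactants: 6 2,3-dimethoxy-5-(6,7,8-trimethoxy-4-oxo-4H-chromen-2-yl)phenyl pivalate
Product: 7 2-(3-hydroxy-4,5-dimethoxyphenyl)-6,7,8-trimethoxy-4H-chromen-4-one
Conditions: K2CO3 (1.2 equiv), MeOH/THF, rt; dilute aq. HCl work-up
Reagents that add atoms: none
Why: base-mediated transesterification (methanolysis) of an aryl ester, in which methoxide attacks the pivaloyl carbonyl and expels the stabilised phenoxide while the methyl ethers and the 4-pyranone should be untouched at room temperature.

**Compound list**

1 | 3-hydroxy-4,5-dimethoxybenzoic acid | COc1cc(C(=O)O)cc(O)c1OC | starting material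
2 | 3,4-dimethoxy-5-(pivaloyloxy)benzoic acid | COc1cc(C(=O)O)cc(OC(=O)C(C)(C)C)c1OC | intermediate
3 | 3,4-dimethoxy-5-(pivaloyloxy)benzoyl chloride | COc1cc(C(=O)Cl)cc(OC(=O)C(C)(C)C)c1OC | intermediate
4 | 1-(3,4,5-trimethoxyphenyl)ethanone (3,4,5-trimethoxyacetophenone) | CC(=O)c1cc(OC)c(OC)c(OC)c1 | starting material
5 | 2,3-dimethoxy-5-[3-oxo-3-(3,4,5-trimethoxyphenyl)propanoyl]phenyl pivalate | COc1cc(C(=O)CC(=O)c2cc(OC)c(OC)c(OC(=O)C(C)(C)C)c2)cc(OC)c1OC | intermediate
6 | 2,3-dimethoxy-5-(6,7,8-trimethoxy-4-oxo-4H-chromen-2-yl)phenyl pivalate | COc1cc(-c2cc(=O)c3cc(OC)c(OC)c(OC)c3o2)cc(OC(=O)C(C)(C)C)c1OC | intermediate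
7 | 2-(3-hydroxy-4,5-dimethoxyphenyl)-6,7,8-trimethoxy-4H-chromen-4-one | COc1cc(-c2cc(=O)c3cc(OC)c(OC)c(OC)c3o2)cc(O)c1OC | target

**Step count**

Total steps: 5. Longest linear sequence: 5 steps (1 → 2 → 3 → 5 → 6 → 7; ketone 4 is purchased and enters in step 3).

**Steps most likely to fail**

Step 4 (the unprecedented anodic closure). The intramolecular C–O bond formation may be outrun by intermolecular coupling of the oxidised diketone at C3, by closure onto ring B, or by further oxidation of the methoxylated product. The fallback forms the same O1–C8a bond by known chemistry. It sets out from ketone 4 and acid chloride 3 and returns at 6. Ketone 4 would be brominated on the ring with N-bromosuccinimide in acetonitrile to 1-(2-bromo-3,4,5-trimethoxyphenyl)ethanone F1. F1 would be C-acylated with 3 under the MgBr2·OEt2/i-Pr2NEt conditions of step 3 to 5-[3-(2-bromo-3,4,5-trimethoxyphenyl)-3-oxopropanoyl]-2,3-dimethoxyphenyl pivalate F2. The enolate of F2 would then be closed by intramolecular Ullmann-type O-arylation (CuI, 1,10-phenanthroline, K2CO3, DMF, 90 °C) to give 6. Should the pivalate be partly lost under these conditions, the material would simply be the target 7.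

Step 3. Acylation may stall with the electron-rich, ortho-unhindered but deactivated aroyl chloride, or over-acylation at oxygen may compete. The fallback replaces acylation by an aldol addition and oxidation. It sets out from 3 and 4 and returns at 5. Acid chloride 3 would be reduced with LiAlH(O-t-Bu)3 (THF, −78 °C) to 5-formyl-2,3-dimethoxyphenyl pivalate F3. The lithium enolate of 4 (LiN(i-Pr)2, THF, −78 °C) would add to F3 to give racemic 5-[1-hydroxy-3-oxo-3-(3,4,5-trimethoxyphenyl)propyl]-2,3-dimethoxyphenyl pivalate F4. Oxidation of F4 with Dess–Martin periodinane (CH2Cl2, rt) should deliver diketone 5.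

Step 1. Competing hydrolysis of the acylating agent and acylation at the carboxylate may leave the methoxyl-flanked phenol incompletely esterified. The fallback uses exhaustive acylation followed by selective hydrolysis. It sets out from 1 and returns at 2. Acid 1 would be treated with excess pivaloyl chloride (pyridine, DMAP cat., CH2Cl2) to give 3,4-dimethoxy-5-(pivaloyloxy)benzoic pivalic anhydride F5. The anhydride link alone would then be hydrolysed (NaHCO3, THF/H2O, rt; acidify) to give 2.

**Further compounds**

F1 | step 4 | 1-(2-bromo-3,4,5-trimethoxyphenyl)ethanone | CC(=O)c1cc(OC)c(OC)c(OC)c1Br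
F2 | step 4 | 5-[3-(2-bromo-3,4,5-trimethoxyphenyl)-3-oxopropanoyl]-2,3-dimethoxyphenyl pivalate | COc1cc(C(=O)CC(=O)c2cc(OC)c(OC)c(OC(=O)C(C)(C)C)c2)c(Br)c(OC)c1OC
F3 | step 3 | 5-formyl-2,3-dimethoxyphenyl pivalate | COc1cc(C=O)cc(OC(=O)C(C)(C)C)c1OC
F4 | step 3 | 5-[1-hydroxy-3-oxo-3-(3,4,5-trimethoxyphenyl)propyl]-2,3-dimethoxyphenyl pivalate (racemic) | COc1cc(C(=O)CC(O)c2cc(OC)c(OC)c(OC(=O)C(C)(C)C)c2)cc(OC)c1OC
F5 | step 1 | 3,4-dimethoxy-5-(pivaloyloxy)benzoic pivalic anhydride | COc1cc(C(=O)OC(=O)C(C)(C)C)cc(OC(=O)C(C)(C)C)c1OC
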